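No rate constant is given for this flask, so I reckon with a quantity read from the runs: the split S, or selectivity factor, defined as isomer of the product over target, summed over the last two readings of both runs, 0.423. Target's share of the two products is then 1/(1+S), or 70.3%.

| flask | starting material | gas | remark | time |
|---|---|---|---|---|
| beta | 2.5 mM | 2.1 mM (held) | run made earlier |  |
| theta | 10 mM | 2.1 mM (held) | run made earlier |  |
| flask | 5.0 mM | 2.1 mM (held) |  | 3.0 min |

| run | time / min | isomer of the product / % | target / % | starting material / % |
|---|---|---|---|---|
| beta | 0.417 | 16.3 | 41.0 | 36.7 |
| beta | 1.33 | 29.9 | 69.1 | 1.1 |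
| beta | 2.50 | 29.2 | 70.7 | 0 |
| beta | 4.00 | 30.5 | 69.7 | 0.8 |
| theta | 0.250 | 6.7 | 16.5 | 68.3 |
| theta | 0.667 | 17.6 | 41.6 | 36.1 |
| theta | 1.50 | 28.2 | 67.9 | 4.8 |
| theta | 4.00 | 29.9 | 70.1 | 0.4 |

(readings scatter by 0.5 percentage points)

- at the start none of the gas is in solution
- a reading or a percentage of target counts all its forms, free or not

- ratio of isomer of the product to target at 4.0 s
- ratio of isomer of the product to target at 3.0 min
- which of isomer of the product and target there is more of at 3.0 min

Does S depend on the charge? Read apart, the beta run gives 0.425 from 2.5 mM and the theta run 0.421 from 10 mM. I read no dependence, and the flask's 5.0 mM lies between those charges.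

But the theta run's first reading lacks 8.50% of the charge, and its last sums to 100%. Could that hidden material favour one product? It must pass into the products, yet the ratio at that first reading is 0.406, and a scatter of 0.5 percentage points on readings of 6.7% and 16.5% covers its distance from S. I can read no preference.

And at 4.0 s? That time is earlier than any reading, and none of the gas is in solution at the start, so this is extrapolation. I commit to S at both times, with target leading at 3.0 min, its share being larger than the isomer's.

The forecast gives 0.41 at 4.0 s, slightly below my S, and 0.425 at 3.0 min, with target leading, holding that “the two products form in parallel at a fixed split”.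

The flask gives 0.425 at 4.0 s and 0.425 at 3.0 min, and target leads with 70.2% against 29.8%.

    starting material ⇌ other conformer (K = 0.140, k = 2.80 s⁻¹)
    starting material + partner → target (k = 24.0 M⁻¹ s⁻¹)
    partner + other conformer → isomer of the product (k = 73.0 M⁻¹ s⁻¹)
    crystals ⇌ target, rate k4*(cs4 - [target]) while solid is left; crystals form when [target] > cs4 (solubility = 4.80 mM, k = 15.0 s⁻¹)
    gas ⇌ partner, rate k5*(csat - [partner]) (kL = 0.130 s⁻¹)

The neighbouring flask changes one setting: it holds 20 mM of starting material, a charge larger than either run's. The same reckoning carries S over to it, with target at 70.3%. That flask shows 0.425 at 4.0 s and 0.425 at 3.0 min, still below one, and target stands at 70.0% of its charge, all forms counted. Of the charge, 0.17% remains as starting material. At 3.00 min, crystals in the neighbouring flask make up 46.0% of its charge, counted within that target, against 0% in the first flask.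

The runs stem from a simulated flask on assumed constants.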